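A direct plan would start from 2,4-dihydroxyacetophenone A1 and build the prenyl group by O-allylation, aromatic Claisen rearrangement to 3-allyl-2,4-dihydroxyacetophenone A2 and olefin cross metathesis.
It would then mask the 4-OH as a methoxymethyl ether so that the chelated 2-OH could be methylated (ketone A3), condense the enolate of A3 with methyl 4-(methoxymethoxy)benzoate A4 to the protected diketone A5, and end with acid cleavage of both acetals.
Its first weak point would be the allyl ether/rearrangement/metathesis sequence: three operations for one C5 unit, with the choice between C3 and C5 of ring A left to a hydrogen-bond bias.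
Its second would be the protect-then-methylate detour (plus a protection on ring B): steps that add no skeletal complexity, forced because the oxygen that must carry the methyl group is the least reactive one.
Its third would be the closing acid cleavage on the finished diketone, the step least welcome on late material, since the freed ortho-prenylphenol could add to its own double bond (chroman) under the acid that removes the acetals.

**Plan of the new route**
The retrosynthesis first takes the carbonyl next to ring B back to an alkyne (formal hydration of diaryl ynone 10), then cuts ring A itself across C1–C2 and C5–C6 by a retro Alder–Rickert step into terminal ynone 8 and cyclohexadiene 4.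
Ring B is bought; ring A arises last, in the key step, from cyclohexane-1,3-dione carried as a partly saturated ring and aromatised by loss of ethylene.
The feature that allows this: ring A is a resorcinol monomethyl ether with the prenyl group on C3 between the two oxygens, the acyl group at C1 ortho to C2–OMe and para to C4–OH, and C5 and C6 both CH. This is the exact pattern that a 1-methoxy-2-alkyl-3-silyloxycyclohexa-1,3-diene and a terminal ynone deliver.
The prenyl group enters at C2 of the dione, the only doubly activated carbon, so no rearrangement, no metathesis and no C3/C5 question arise. The two dione oxygens are equivalent, so a single O-methylation tells them apart without any phenol protection.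
The silyl groups come with the diene and with the ring B iodide and fall to fluoride, so no acetal has to be cleaved by acid beside the prenylphenol.

Key step: step 6

Assumption: tert-butyl(4-iodophenoxy)dimethylsilane and penta-1,4-diyn-3-ol are taken as catalogue compounds.

Step 1
Reactants: 1 cyclohexane-1,3-dione
Product: 2 2-(3-methylbut-2-enyl)cyclohexane-1,3-dione
Conditions: prenyl bromide (1.0 equiv), KOH (1.0 equiv), H2O, 0 °C to rt, 20 h; AcOH to pH 5
Reagents that add atoms: prenyl bromide (1-bromo-3-methylbut-2-ene) CC(C)=CCBr
Why: C-Alkylation (SN2) of a cyclic 1,3-dione enolate, in which C2 is the only doubly activated carbon so the prenyl group can only arrive between the two oxygens, water hydrogen-bonds the enolate oxygens and favours C- over O-alkylation, and no stereocentre arises.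

Step 2
Reactants: 2 2-(3-methylbut-2-enyl)cyclohexane-1,3-dione
Product: 3 3-methoxy-2-(3-methylbut-2-enyl)cyclohex-2-en-1-one
Conditions: Me2SO4 (1.3 equiv), K2CO3 (2 equiv), acetone, reflux, 6 h
Reagents that add atoms: dimethyl sulfate COS(=O)(=O)OC
Why: O-Methylation of a vinylogous acid (enol ether formation) in which the two oxygens of 2 are equivalent by symmetry so one methylation differentiates them, the hard sulfate favours O- over C-methylation, and base is used because acid would close the enol onto the prenyl double bond.

Step 3
Reactants: 3 3-methoxy-2-(3-methylbut-2-enyl)cyclohex-2-en-1-one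
Product: 4 1-methoxy-2-(3-methylbut-2-enyl)-3-(tert-butyldimethylsilyloxy)cyclohexa-1,3-diene
Conditions: lithium diisopropylamide (1.1 equiv), THF, −78 °C, 45 min; TBSCl (1.2 equiv), DMPU, −78 °C to rt; non-aqueous work-up, used without chromatography
Reagents that add atoms: tert-butyldimethylsilyl chloride (TBSCl) CC(C)(C)[Si](C)(C)Cl
Why: Kinetic α′-deprotonation of a vinylogous ester and O-silylation (silyl dienol ether formation), in which the amide base removes the proton next to the carbonyl and not the γ-proton, so the cross-conjugated 1-methoxy-3-silyloxy diene held s-cis by the ring should result.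

Step 4
Reactants: 5 tert-butyl(4-iodophenoxy)dimethylsilane; 6 penta-1,4-diyn-3-ol (3 equiv)
Product: 7 1-[4-(tert-butyldimethylsilyloxy)phenyl]penta-1,4-diyn-3-ol (racemic)
Conditions: PdCl2(PPh3)2 (2 mol %), CuI (4 mol %), Et3N (3 equiv), THF, rt, degassed
Reagents that add atoms: none
Why: Sonogashira coupling in which the symmetric diynol is used in excess so that mono-arylation should dominate, and the carbinol stereocentre that appears is racemic and is erased in step 5.

Step 5
Reactants: 7 1-[4-(tert-butyldimethylsilyloxy)phenyl]penta-1,4-diyn-3-ol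
Product: 8 1-[4-(tert-butyldimethylsilyloxy)phenyl]penta-1,4-diyn-3-one
Conditions: MnO2 (activated, 15 equiv), CH2Cl2, 0 °C to rt, 2 h; filtered and used at once
Reagents that add atoms: none
Why: MnO2 oxidation of a doubly propargylic alcohol to the ketone under neutral heterogeneous conditions that should leave the aryl silyl ether and both alkynes untouched.

Step 6
Reactants: 4 1-methoxy-2-(3-methylbut-2-enyl)-3-(tert-butyldimethylsilyloxy)cyclohexa-1,3-diene; 8 1-[4-(tert-butyldimethylsilyloxy)phenyl]penta-1,4-diyn-3-one (1.2 equiv)
Product: 10 1-[4-(tert-butyldimethylsilyloxy)-2-methoxy-3-(3-methylbut-2-enyl)phenyl]-3-[4-(tert-butyldimethylsilyloxy)phenyl]prop-2-yn-1-one, via bicyclo[2.2.2]octadiene adduct 9 (not isolated)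
Conditions: o-xylene (0.3 M), 80 °C, 6 h, then 145 °C, 10 h, N2 sweep
Reagents that add atoms: none
Why: Alder–Rickert sequence, a normal-electron-demand [4+2] cycloaddition followed by a retro-[4+2] loss of ethylene: the ring-locked s-cis diene 4 adds across the terminal C≡C of 8 to give adduct 9, whose saturated two-carbon bridge leaves as ethylene on further heating, so ring A appears aromatic with its OMe kept, because aromatisation does not pass through loss of methanol. The closest known reaction type is the synthesis of 4-hydroxy-2-methoxybenzoates and aryl ketones from 1-methoxy-3-silyloxycyclohexa-1,3-dienes and propiolates or ynones. Ring A is closed in an intermolecular [4+2] mode (target bonds C1–C2 and C5–C6 formed in one event) and released by cycloreversion; no stereocentre survives, the two bridgehead centres of 9 being erased with the bridge. Regiochemistry is needed and is secured by the diene: the OMe at its C1 and the silyloxy group at its C3 both push electron density to the unsubstituted terminus C4, which bonds to the electron-poor β-CH of the ynone, so the acyl-bearing carbon joins the OMe-bearing terminus and the ketone ends ortho to OMe and para to the silyloxy group, with the prenyl group between the two oxygens. Chemoselectivity between the two alkynes of 8 is needed and rests on the terminal one being unhindered and more electrophilic, whereas the aryl-capped one is β-substituted and fed by the para-silyloxyphenyl donor; the small excess of 8 guards against twofold addition.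

Step 7
Reactants: 10 1-[4-(tert-butyldimethylsilyloxy)-2-methoxy-3-(3-methylbut-2-enyl)phenyl]-3-[4-(tert-butyldimethylsilyloxy)phenyl]prop-2-yn-1-one
Product: 13 1-[4-hydroxy-2-methoxy-3-(3-methylbut-2-enyl)phenyl]-3-(4-hydroxyphenyl)propane-1,3-dione, via bis-silyl morpholino enaminone 11 (not isolated), via bisphenol morpholino enaminone 12 (not isolated)
Conditions: morpholine (3 equiv), THF, 40 °C, 4 h; Bu4NF (2.4 equiv), 0 °C, 30 min; aq. AcOH/NaOAc buffer (pH 4), 35 °C, 3 h
Reagents that add atoms: water O
Why: Aza-Michael addition of a secondary amine to the ynone, fluoride cleavage of the aryl silyl ethers and hydrolysis of the vinylogous amide (formal ynone hydration), in which the amine adds only at the β-carbon and so places the second carbonyl on the carbon attached to ring B, the buffer is far too weak to protonate the prenyl double bond, the 2-OMe group rules out flavone closure, and no stereocentre is formed.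

**Compound list**
1 | cyclohexane-1,3-dione | O=C1CCCC(=O)C1 | starting material
2 | 2-(3-methylbut-2-enyl)cyclohexane-1,3-dione | CC(C)=CCC1C(=O)CCCC1=O | intermediate
3 | 3-methoxy-2-(3-methylbut-2-enyl)cyclohex-2-en-1-one | COC1=C(CC=C(C)C)C(=O)CCC1 | intermediate
4 | 1-methoxy-2-(3-methylbut-2-enyl)-3-(tert-butyldimethylsilyloxy)cyclohexa-1,3-diene | COC1=C(CC=C(C)C)C(O[Si](C)(C)C(C)(C)C)=CCC1 | intermediate
5 | tert-butyl(4-iodophenoxy)dimethylsilane | CC(C)(C)[Si](C)(C)Oc1ccc(I)cc1 | starting material
6 | penta-1,4-diyn-3-ol | C#CC(O)C#C | starting material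
7 | 1-[4-(tert-butyldimethylsilyloxy)phenyl]penta-1,4-diyn-3-ol (racemic) | C#CC(O)C#Cc1ccc(O[Si](C)(C)C(C)(C)C)cc1 | intermediate
8 | 1-[4-(tert-butyldimethylsilyloxy)phenyl]penta-1,4-diyn-3-one | C#CC(=O)C#Cc1ccc(O[Si](C)(C)C(C)(C)C)cc1 | intermediate
9 | 1-[1-methoxy-6-(3-methylbut-2-enyl)-5-(tert-butyldimethylsilyloxy)bicyclo[2.2.2]octa-2,5-dien-2-yl]-3-[4-(tert-butyldimethylsilyloxy)phenyl]prop-2-yn-1-one (racemic, transient, not isolated) | COC12CCC(C=C1C(=O)C#Cc1ccc(O[Si](C)(C)C(C)(C)C)cc1)C(O[Si](C)(C)C(C)(C)C)=C2CC=C(C)C | intermediate
10 | 1-[4-(tert-butyldimethylsilyloxy)-2-methoxy-3-(3-methylbut-2-enyl)phenyl]-3-[4-(tert-butyldimethylsilyloxy)phenyl]prop-2-yn-1-one | COc1c(C(=O)C#Cc2ccc(O[Si](C)(C)C(C)(C)C)cc2)ccc(O[Si](C)(C)C(C)(C)C)c1CC=C(C)C | intermediate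
11 | (E)-1-[4-(tert-butyldimethylsilyloxy)-2-methoxy-3-(3-methylbut-2-enyl)phenyl]-3-[4-(tert-butyldimethylsilyloxy)phenyl]-3-(morpholin-4-yl)prop-2-en-1-one (E expected, not isolated) | COc1c(C(=O)/C=C(/N2CCOCC2)c2ccc(O[Si](C)(C)C(C)(C)C)cc2)ccc(O[Si](C)(C)C(C)(C)C)c1CC=C(C)C | intermediate
12 | (E)-1-[4-hydroxy-2-methoxy-3-(3-methylbut-2-enyl)phenyl]-3-(4-hydroxyphenyl)-3-(morpholin-4-yl)prop-2-en-1-one (E expected, not isolated) | COc1c(C(=O)/C=C(/N2CCOCC2)c2ccc(O)cc2)ccc(O)c1CC=C(C)C | intermediate
13 | 1-[4-hydroxy-2-methoxy-3-(3-methylbut-2-enyl)phenyl]-3-(4-hydroxyphenyl)propane-1,3-dione (CNP0308388.0, achiral) | COc1c(C(=O)CC(=O)c2ccc(O)cc2)ccc(O)c1CC=C(C)C | target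

Total step count: 7. Longest linear sequence: 5 (steps 1, 2, 3, 6, 7).

**Steps most likely to fail**

Step 6. What may go wrong: cycloaddition at the aryl-capped alkyne or twofold addition, thermal oligomerisation of the diynone before it is trapped, or conjugate (Mukaiyama–Michael) addition of the silyl dienol ether in place of cycloaddition. The fallback sets out from 4 and comes back at 13. Diene 4 would be heated with methyl propiolate, a dienophile with a single alkyne, to give by way of methyl 1-methoxy-6-(3-methylbut-2-enyl)-5-(tert-butyldimethylsilyloxy)bicyclo[2.2.2]octa-2,5-diene-2-carboxylate F1 and loss of ethylene the ester methyl 4-(tert-butyldimethylsilyloxy)-2-methoxy-3-(3-methylbut-2-enyl)benzoate F2. A crossed Claisen condensation of F2 with the lithium enolate of commercial 4′-(tert-butyldimethylsilyloxy)acetophenone (LiN(SiMe3)2, THF) should give 1-[4-(tert-butyldimethylsilyloxy)-2-methoxy-3-(3-methylbut-2-enyl)phenyl]-3-[4-(tert-butyldimethylsilyloxy)phenyl]propane-1,3-dione F3. Bu4NF buffered with AcOH would then free both phenols to give 13.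

Step 7. What may go wrong: slow amine addition to the electron-rich ynone once a silyl group is lost early, or incomplete hydrolysis of the vinylogous amide at pH 4. The fallback sets out from 10 and comes back at 13. A PMe3-catalysed oxa-Michael addition of 2-(trimethylsilyl)ethanol to 10 should give (E)-1-[4-(tert-butyldimethylsilyloxy)-2-methoxy-3-(3-methylbut-2-enyl)phenyl]-3-[4-(tert-butyldimethylsilyloxy)phenyl]-3-[2-(trimethylsilyl)ethoxy]prop-2-en-1-one F4. A single treatment with Bu4NF (THF, rt to 50 °C) should cleave both aryl silyl ethers and fragment the silylethyl enol ether to the diketonate, which gives 13 on buffered work-up without any acid hydrolysis.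

Step 4. What may go wrong: twofold arylation of the diynol, copper-mediated oxidative dimerisation of the terminal alkyne, or base-induced isomerisation of the skipped diynol. The fallback sets out from 5 and comes back at 7, building the two alkynes one after the other. Sonogashira coupling of 5 with prop-2-yn-1-ol should give 3-[4-(tert-butyldimethylsilyloxy)phenyl]prop-2-yn-1-ol F5, and MnO2 oxidation should give 3-[4-(tert-butyldimethylsilyloxy)phenyl]prop-2-ynal F6. Addition of ethynylmagnesium bromide (THF, −40 °C) to F6 would give 7.

**Further compounds**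
F1 | step 6 | methyl 1-methoxy-6-(3-methylbut-2-enyl)-5-(tert-butyldimethylsilyloxy)bicyclo[2.2.2]octa-2,5-diene-2-carboxylate (racemic, not isolated) | COC12CCC(C=C1C(=O)OC)C(O[Si](C)(C)C(C)(C)C)=C2CC=C(C)C
F2 | step 6 | methyl 4-(tert-butyldimethylsilyloxy)-2-methoxy-3-(3-methylbut-2-enyl)benzoate | COC(=O)c1ccc(O[Si](C)(C)C(C)(C)C)c(CC=C(C)C)c1OC
F3 | step 6 | 1-[4-(tert-butyldimethylsilyloxy)-2-methoxy-3-(3-methylbut-2-enyl)phenyl]-3-[4-(tert-butyldimethylsilyloxy)phenyl]propane-1,3-dione | COc1c(C(=O)CC(=O)c2ccc(O[Si](C)(C)C(C)(C)C)cc2)ccc(O[Si](C)(C)C(C)(C)C)c1CC=C(C)C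
F4 | step 7 | (E)-1-[4-(tert-butyldimethylsilyloxy)-2-methoxy-3-(3-methylbut-2-enyl)phenyl]-3-[4-(tert-butyldimethylsilyloxy)phenyl]-3-[2-(trimethylsilyl)ethoxy]prop-2-en-1-one | COc1c(C(=O)/C=C(/OCC[Si](C)(C)C)c2ccc(O[Si](C)(C)C(C)(C)C)cc2)ccc(O[Si](C)(C)C(C)(C)C)c1CC=C(C)C
F5 | step 4 | 3-[4-(tert-butyldimethylsilyloxy)phenyl]prop-2-yn-1-ol | OCC#Cc1ccc(O[Si](C)(C)C(C)(C)C)cc1
F6 | step 4 | 3-[4-(tert-butyldimethylsilyloxy)phenyl]prop-2-ynal | O=CC#Cc1ccc(O[Si](C)(C)C(C)(C)C)cc1
A1 | direct plan | 2,4-dihydroxyacetophenone | CC(=O)c1ccc(O)cc1O
A2 | direct plan | 3-allyl-2,4-dihydroxyacetophenone | CC(=O)c1ccc(O)c(CC=C)c1O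
A3 | direct plan | 2-methoxy-4-(methoxymethoxy)-3-(3-methylbut-2-enyl)acetophenone | CC(=O)c1ccc(OCOC)c(CC=C(C)C)c1OC
A4 | direct plan | methyl 4-(methoxymethoxy)benzoate | COC(=O)c1ccc(OCOC)cc1
A5 | direct plan | 1-[2-methoxy-4-(methoxymethoxy)-3-(3-methylbut-2-enyl)phenyl]-3-[4-(methoxymethoxy)phenyl]propane-1,3-dione | COCOc1ccc(cc1)C(=O)CC(=O)c1ccc(OCOC)c(CC=C(C)C)c1OC
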